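The dihydrofuran ring is disconnected at O1–C7a. C7a lies para to the C5 acetyl group, so in an open-chain precursor a fluorine on that carbon is activated for intramolecular SNAr by the C2 oxygen. One operation thus closes the five-membered ring and forges the aryl ether without touching C2 or C3, whose anti relationship and absolute configuration are set beforehand by an enamine aldol of hydroxyacetone with a fluoro aldehyde. The precursor is an anti 1-aryl-3-methylbut-3-ene-1,2-diol carrying ortho fluorine, para-disposed acetyl and an O-allyl-masked C6 phenol. Deallylation and acylation of the C3 hydroxyl with separately made O-acetylsarracinic acid complete the target.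

Key step: step 7

Remark: the side-chain alkene is read from the SMILES as Z (ester carbonyl cis to the methyl group) and the ring as trans-(2R,3S); the four starting materials are taken to be commercial.

Step 1
Reactants: 1 4'-fluoro-2'-hydroxyacetophenone
Product: 2 5-acetyl-2-fluoro-4-hydroxybenzaldehyde
Conditions: hexamethylenetetramine, CF3CO2H, 85 °C; aqueous HCl work-up
Reagents that add atoms: hexamethylenetetramine, C1N2CN3CN1CN(C2)C3; water, O
Why: Duff formylation: the iminium electrophile from hexamethylenetetramine in CF3CO2H should attack para to the phenol (ortho to F, meta to acetyl), because the only other activated carbon is flanked by OH and F, and hydrolysis releases the aldehyde.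

Step 2
Reactants: 2 5-acetyl-2-fluoro-4-hydroxybenzaldehyde; 3 allyl bromide
Product: 4 5-acetyl-4-(allyloxy)-2-fluorobenzaldehyde
Conditions: K2CO3, DMF, rt
Reagents that add atoms: none
Why: Williamson etherification of the acidic, carbonyl-stabilised phenoxide with a reactive allylic bromide at room temperature, where SN2 alkylation should outrun any attack of this weakly nucleophilic phenoxide on the activated aryl fluoride.

Step 3
Reactants: 4 5-acetyl-4-(allyloxy)-2-fluorobenzaldehyde; 5 hydroxyacetone (excess)
Product: 6 (3S,4S)-4-[5-acetyl-4-(allyloxy)-2-fluorophenyl]-3,4-dihydroxybutan-2-one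
Conditions: L-proline (30 mol %), DMF, 4 °C
Reagents that add atoms: none
Why: Proline-catalysed direct aldol (enamine catalysis): the (E)-enamine formed at the hydroxylated carbon of hydroxyacetone should add to the aldehyde through the carboxylic acid-organised transition state and set C3 and C4 as the anti (3S,4S) diol, the aryl methyl ketone being a far poorer donor and acceptor; any syn isomer is to be removed by chromatography here or after step 4.

Step 4
Reactants: 6 (3S,4S)-4-[5-acetyl-4-(allyloxy)-2-fluorophenyl]-3,4-dihydroxybutan-2-one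
Product: 7 (3S,4S)-4-[5-acetyl-4-(allyloxy)-2-fluorophenyl]-3,4-bis(triethylsilyloxy)butan-2-one
Conditions: Et3SiCl, imidazole, DMF, 0 °C to rt
Reagents that add atoms: chlorotriethylsilane, CC[Si](Cl)(CC)CC
Why: Standard silylation of both secondary hydroxyls masks the β-hydroxy ketone against retro-aldol and elimination in the basic step that follows, and an acyclic bis-silyl ether, unlike a cis-fused cyclic acetal, gives the α-carbon no thermodynamic incentive to epimerise.

Step 5
Reactants: 7 (3S,4S)-4-[5-acetyl-4-(allyloxy)-2-fluorophenyl]-3,4-bis(triethylsilyloxy)butan-2-one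
Product: 8 1-{2-(allyloxy)-4-fluoro-5-[(1S,2R)-3-methyl-1,2-bis(triethylsilyloxy)but-3-en-1-yl]phenyl}ethanone
Conditions: Ph3PCH3Br (1.1 equiv), KN(SiMe3)2, THF, −78 to 0 °C
Reagents that add atoms: methyltriphenylphosphonium bromide, C[P+](c1ccccc1)(c1ccccc1)c1ccccc1.[Br-]
Why: Wittig methylenation with a slight excess of ylide at low temperature should take place at the inductively activated α-silyloxy methyl ketone much faster than at the aryl ketone, which is conjugated, flanked by the ortho allyloxy group and electronically a vinylogous ester.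

Step 6
Reactants: 8 1-{2-(allyloxy)-4-fluoro-5-[(1S,2R)-3-methyl-1,2-bis(triethylsilyloxy)but-3-en-1-yl]phenyl}ethanone
Product: 9 (1S,2R)-1-[5-acetyl-4-(allyloxy)-2-fluorophenyl]-3-methylbut-3-ene-1,2-diol
Conditions: HF·pyridine, pyridine, THF, 0 °C to rt
Reagents that add atoms: none
Why: Fluoride-driven cleavage of both triethylsilyl ethers under pyridine-buffered conditions, mild enough to leave the benzylic and allylic carbinols, the allyl ether and the aryl fluoride untouched.

Step 7
Reactants: 9 (1S,2R)-1-[5-acetyl-4-(allyloxy)-2-fluorophenyl]-3-methylbut-3-ene-1,2-diol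
Product: 10 1-[(2R,3S)-6-(allyloxy)-3-hydroxy-2-(prop-1-en-2-yl)-2,3-dihydro-1-benzofuran-5-yl]ethanone
Conditions: KOtBu (1.1 equiv), THF (0.02 M), 0 °C to rt
Reagents that add atoms: none
Why: Deprotonation gives the C2 alkoxide, which adds to the fluorine-bearing carbon (the future C7a) to form an anionic σ-adduct whose charge is delocalised onto the para acetyl oxygen, and loss of fluoride restores the arene (addition–elimination SNAr). The closest known reaction type is the intramolecular SNAr of alkoxides onto ortho-fluoroarenes activated by a para acyl group, an established entry to 2,3-dihydrobenzofurans. The dihydrofuran ring closes in a 5-exo-trig sense by formation of the O1–C7a bond. No stereocentre is created: C2 and C3 are carried over from the anti diol because neither C–O bond is broken, so the anti diol maps onto the trans ring. Only chemoselectivity is required, and the substrate supplies it: the benzylic alkoxide could close only a four-membered ring, and the O-allyl group keeps the C6 oxygen from becoming a deactivating phenoxide. About one equivalent of base at high dilution is chosen so that the enolisable acetyl group is not held entirely as its deactivating enolate and intermolecular substitution stays slow.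

Step 8
Reactants: 10 1-[(2R,3S)-6-(allyloxy)-3-hydroxy-2-(prop-1-en-2-yl)-2,3-dihydro-1-benzofuran-5-yl]ethanone
Product: 11 1-[(2R,3S)-3,6-dihydroxy-2-(prop-1-en-2-yl)-2,3-dihydro-1-benzofuran-5-yl]ethanone
Conditions: Pd(PPh3)4 (3 mol %), morpholine, THF, rt
Reagents that add atoms: none
Why: Tsuji–Trost-type deallylation: zerovalent palladium ionises the unhindered primary allyl aryl ether, whose leaving group is an acetyl-stabilised phenoxide, and morpholine captures the allyl unit, whereas the ring C2–O1 allylic ether is secondary and sits on a 2-methyl-substituted alkene and should ionise far more slowly.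

Step 9
Reactants: 12 (E)-but-2-enal (crotonaldehyde)
Product: 13 (Z)-2-iodobut-2-enal
Conditions: I2, K2CO3, DMAP (20 mol %), THF/H2O (1:1), rt
Reagents that add atoms: iodine, II
Why: α-Iodination of an enal by conjugate addition of the amine catalyst, iodination of the resulting enolate and elimination (Morita–Baylis–Hillman-type manifold), which replaces the α-hydrogen and therefore leaves iodine cis to the methyl group (Z).

Step 10
Reactants: 13 (Z)-2-iodobut-2-enal
Product: 14 (Z)-2-iodobut-2-en-1-ol
Conditions: NaBH4, MeOH, 0 °C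
Reagents that add atoms: none
Why: Chemoselective 1,2-reduction of the aldehyde by borohydride, which does not touch the alkenyl iodide or the alkene geometry.

Step 11
Reactants: 14 (Z)-2-iodobut-2-en-1-ol
Product: 16 (Z)-2-(hydroxymethyl)but-2-enoic acid, via alkenyllithium alkoxide 15 (not isolated)
Conditions: NaH, THF, 0 °C; t-BuLi (2.1 equiv), −78 °C; CO2; aqueous HCl
Reagents that add atoms: carbon dioxide, O=C=O
Why: After deprotonation of the hydroxyl, iodine–lithium exchange with two equivalents of tert-butyllithium gives a configurationally stable alkenyllithium that is carboxylated by CO2 with retention, so the carboxyl group ends cis to the methyl group (Z).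

Step 12
Reactants: 16 (Z)-2-(hydroxymethyl)but-2-enoic acid
Product: 18 (Z)-2-(acetoxymethyl)but-2-enoic acid, via mixed acetic anhydride 17 (not isolated)
Conditions: Ac2O (2.5 equiv), pyridine, CH2Cl2, 0 °C to rt; then H2O, rt
Reagents that add atoms: acetic anhydride, CC(=O)OC(C)=O
Why: Acetylation of the primary alcohol with acetic anhydride and pyridine; the carboxyl group is converted in parallel into a mixed anhydride, which water cleaves at the more electrophilic acetyl carbonyl during the quench to return the free acid.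

Step 13
Reactants: 18 (Z)-2-(acetoxymethyl)but-2-enoic acid; 11 1-[(2R,3S)-3,6-dihydroxy-2-(prop-1-en-2-yl)-2,3-dihydro-1-benzofuran-5-yl]ethanone
Product: 20 (2R,3S)-5-acetyl-6-hydroxy-2-(prop-1-en-2-yl)-2,3-dihydro-1-benzofuran-3-yl (2Z)-2-(acetoxymethyl)but-2-enoate, via acid chloride 19 (not isolated)
Conditions: 1-chloro-N,N,2-trimethylprop-1-en-1-amine, CH2Cl2, 0 °C; then 11, 2,4,6-collidine, CH2Cl2, −20 to 0 °C
Reagents that add atoms: none
Why: Acylation of the secondary C3 alcohol by the acid chloride generated under neutral conditions; the C6 hydroxyl is a weakly nucleophilic vinylogous acid locked in a hydrogen bond to the C5 acetyl oxygen, and a hindered non-nucleophilic pyridine base at low temperature without acyl-transfer catalyst should avoid phenol acylation, Z-to-E isomerisation or allylic substitution in the side chain and elimination of the C3 ester.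

Compound list
1 | 4'-fluoro-2'-hydroxyacetophenone | CC(=O)c1ccc(F)cc1O | starting material
2 | 5-acetyl-2-fluoro-4-hydroxybenzaldehyde | CC(=O)c1cc(C=O)c(F)cc1O | intermediate
3 | allyl bromide | C=CCBr | starting material
4 | 5-acetyl-4-(allyloxy)-2-fluorobenzaldehyde | CC(=O)c1cc(C=O)c(F)cc1OCC=C | intermediate
5 | hydroxyacetone | CC(=O)CO | starting material
6 | (3S,4S)-4-[5-acetyl-4-(allyloxy)-2-fluorophenyl]-3,4-dihydroxybutan-2-one | CC(=O)[C@@H](O)[C@@H](O)c1cc(C(C)=O)c(OCC=C)cc1F | intermediate
7 | (3S,4S)-4-[5-acetyl-4-(allyloxy)-2-fluorophenyl]-3,4-bis(triethylsilyloxy)butan-2-one | CC(=O)[C@@H](O[Si](CC)(CC)CC)[C@@H](O[Si](CC)(CC)CC)c1cc(C(C)=O)c(OCC=C)cc1F | intermediate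
8 | 1-{2-(allyloxy)-4-fluoro-5-[(1S,2R)-3-methyl-1,2-bis(triethylsilyloxy)but-3-en-1-yl]phenyl}ethanone | C=C(C)[C@@H](O[Si](CC)(CC)CC)[C@@H](O[Si](CC)(CC)CC)c1cc(C(C)=O)c(OCC=C)cc1F | intermediate
9 | (1S,2R)-1-[5-acetyl-4-(allyloxy)-2-fluorophenyl]-3-methylbut-3-ene-1,2-diol | C=C(C)[C@@H](O)[C@@H](O)c1cc(C(C)=O)c(OCC=C)cc1F | intermediate
10 | 1-[(2R,3S)-6-(allyloxy)-3-hydroxy-2-(prop-1-en-2-yl)-2,3-dihydro-1-benzofuran-5-yl]ethanone | C=C(C)[C@H]1Oc2cc(OCC=C)c(C(C)=O)cc2[C@@H]1O | intermediate
11 | 1-[(2R,3S)-3,6-dihydroxy-2-(prop-1-en-2-yl)-2,3-dihydro-1-benzofuran-5-yl]ethanone | C=C(C)[C@H]1Oc2cc(O)c(C(C)=O)cc2[C@@H]1O | intermediate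
12 | (E)-but-2-enal (crotonaldehyde) | C/C=C/C=O | starting material
13 | (Z)-2-iodobut-2-enal | C/C=C(/C=O)I | intermediate
14 | (Z)-2-iodobut-2-en-1-ol | C/C=C(/CO)I | intermediate
15 | sodium (E)-2-lithiobut-2-en-1-olate (lithium cis to the methyl group) | C/C=C(/C[O-])[Li].[Na+] | intermediate
16 | (Z)-2-(hydroxymethyl)but-2-enoic acid | C/C=C(/CO)C(=O)O | intermediate
17 | acetic (Z)-2-(acetoxymethyl)but-2-enoic anhydride | C/C=C(/COC(C)=O)C(=O)OC(C)=O | intermediate
18 | (Z)-2-(acetoxymethyl)but-2-enoic acid | C/C=C(/COC(C)=O)C(=O)O | intermediate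
19 | (Z)-2-(acetoxymethyl)but-2-enoyl chloride | C/C=C(/COC(C)=O)C(Cl)=O | intermediate
20 | (2R,3S)-5-acetyl-6-hydroxy-2-(prop-1-en-2-yl)-2,3-dihydro-1-benzofuran-3-yl (2Z)-2-(acetoxymethyl)but-2-enoate | C=C(C)[C@H]1Oc2cc(O)c(C(C)=O)cc2[C@@H]1OC(=O)/C(=C\C)COC(C)=O | target

Total step count: 13 (main line steps 1–8 and 13; side-chain acid steps 9–12).
Longest linear sequence: 9 steps (steps 1–8, then step 13).

Steps most likely to fail

Step 3: erosion of both anti/syn and facial selectivity, because aromatic aldehydes are the least selective acceptors in proline-type aldols of hydroxyacetone. The fallback sets out from 4 and returns at 20. It uses the primary-amine variant of the same aldol (O-tert-butyl-D-threonine, NMP, 4 °C), which reacts through the Z-enamine and is reliably syn-selective with aromatic aldehydes, to give (3S,4R)-4-[5-acetyl-4-(allyloxy)-2-fluorophenyl]-3,4-dihydroxybutan-2-one F1. This is taken through the conditions of steps 4 to 6 as (3S,4R)-4-[5-acetyl-4-(allyloxy)-2-fluorophenyl]-3,4-bis(triethylsilyloxy)butan-2-one F2, 1-{2-(allyloxy)-4-fluoro-5-[(1R,2R)-3-methyl-1,2-bis(triethylsilyloxy)but-3-en-1-yl]phenyl}ethanone F3 and the syn diol (1R,2R)-1-[5-acetyl-4-(allyloxy)-2-fluorophenyl]-3-methylbut-3-ene-1,2-diol F4. Ring closure with KOtBu as in step 7 then gives the cis alcohol 1-[(2R,3R)-6-(allyloxy)-3-hydroxy-2-(prop-1-en-2-yl)-2,3-dihydro-1-benzofuran-5-yl]ethanone F5, and deallylation as in step 8 gives 1-[(2R,3R)-3,6-dihydroxy-2-(prop-1-en-2-yl)-2,3-dihydro-1-benzofuran-5-yl]ethanone F6. Mitsunobu esterification of F6 with acid 18 (PPh3, diisopropyl azodicarboxylate, THF, 0 °C) inverts C3 and delivers the trans ester 20.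

Step 13: competing acylation of the phenol, slow reaction of a hindered acyl donor with a hindered alcohol, and geometric isomerisation of the Z alkene if the reaction has to be forced. The fallback sets out from 10 and returns at 20. The only free hydroxyl of 10 is acylated with acid chloride 19 (2,4,6-collidine, CH2Cl2) to give (2R,3S)-5-acetyl-6-(allyloxy)-2-(prop-1-en-2-yl)-2,3-dihydro-1-benzofuran-3-yl (2Z)-2-(acetoxymethyl)but-2-enoate F8. The O-allyl group is then isomerised with [Ir(cod)(PMePh2)2]PF6 (activated with H2, then purged; THF, rt) to the enol ether (2R,3S)-5-acetyl-6-[(E)-prop-1-enyloxy]-2-(prop-1-en-2-yl)-2,3-dihydro-1-benzofuran-3-yl (2Z)-2-(acetoxymethyl)but-2-enoate F9. Neutral cleavage of the enol ether with HgCl2 and HgO in aqueous acetone releases the phenol 20.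

Step 7: conversion of the acetyl group into its enolate, which switches off the activation of C7a, leaving intermolecular substitution or base-induced decomposition to take over. The fallback sets out from 8 and returns at 10. The bis-silyl ether 8 is heated with CsF (0.2–1 equiv) in DMF at 60 °C. Fluoride activates the C2 silyl ether, its oxygen displaces the aryl fluoride, and the released fluoride carries the chain, so no stoichiometric base is present. This fluoride-mediated SNAr of a silyl ether should give 1-[(2R,3S)-6-(allyloxy)-2-(prop-1-en-2-yl)-3-(triethylsilyloxy)-2,3-dihydro-1-benzofuran-5-yl]ethanone F7, which HF·pyridine in THF converts into 10.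

Further compounds
F1 | step 3 | (3S,4R)-4-[5-acetyl-4-(allyloxy)-2-fluorophenyl]-3,4-dihydroxybutan-2-one | CC(=O)[C@@H](O)[C@H](O)c1cc(C(C)=O)c(OCC=C)cc1F
F2 | step 3 | (3S,4R)-4-[5-acetyl-4-(allyloxy)-2-fluorophenyl]-3,4-bis(triethylsilyloxy)butan-2-one | CC(=O)[C@@H](O[Si](CC)(CC)CC)[C@H](O[Si](CC)(CC)CC)c1cc(C(C)=O)c(OCC=C)cc1F
F3 | step 3 | 1-{2-(allyloxy)-4-fluoro-5-[(1R,2R)-3-methyl-1,2-bis(triethylsilyloxy)but-3-en-1-yl]phenyl}ethanone | C=C(C)[C@@H](O[Si](CC)(CC)CC)[C@H](O[Si](CC)(CC)CC)c1cc(C(C)=O)c(OCC=C)cc1F
F4 | step 3 | (1R,2R)-1-[5-acetyl-4-(allyloxy)-2-fluorophenyl]-3-methylbut-3-ene-1,2-diol | C=C(C)[C@@H](O)[C@H](O)c1cc(C(C)=O)c(OCC=C)cc1F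
F5 | step 3 | 1-[(2R,3R)-6-(allyloxy)-3-hydroxy-2-(prop-1-en-2-yl)-2,3-dihydro-1-benzofuran-5-yl]ethanone | C=C(C)[C@H]1Oc2cc(OCC=C)c(C(C)=O)cc2[C@H]1O
F6 | step 3 | 1-[(2R,3R)-3,6-dihydroxy-2-(prop-1-en-2-yl)-2,3-dihydro-1-benzofuran-5-yl]ethanone | C=C(C)[C@H]1Oc2cc(O)c(C(C)=O)cc2[C@H]1O
F7 | step 7 | 1-[(2R,3S)-6-(allyloxy)-2-(prop-1-en-2-yl)-3-(triethylsilyloxy)-2,3-dihydro-1-benzofuran-5-yl]ethanone | C=C(C)[C@H]1Oc2cc(OCC=C)c(C(C)=O)cc2[C@@H]1O[Si](CC)(CC)CC
F8 | step 13 | (2R,3S)-5-acetyl-6-(allyloxy)-2-(prop-1-en-2-yl)-2,3-dihydro-1-benzofuran-3-yl (2Z)-2-(acetoxymethyl)but-2-enoate | C=C(C)[C@H]1Oc2cc(OCC=C)c(C(C)=O)cc2[C@@H]1OC(=O)/C(=C\C)COC(C)=O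
F9 | step 13 | (2R,3S)-5-acetyl-6-[(E)-prop-1-enyloxy]-2-(prop-1-en-2-yl)-2,3-dihydro-1-benzofuran-3-yl (2Z)-2-(acetoxymethyl)but-2-enoate | C=C(C)[C@H]1Oc2cc(O/C=C/C)c(C(C)=O)cc2[C@@H]1OC(=O)/C(=C\C)COC(C)=O
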